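**Plan**

1. Retrosynthesis: the N-methyl group and all benzyl-type protection come off first (one hydrogenolytic reductive methylation). The piperidine (atoms N1'', C2''–C6'') is then cut at two bonds at once, C3''–C4'' and N1''–C2''. This leaves a 6-vinylflavanone and a 3-aminopropyl radical drawn from Cbz-protected 4-aminobutanoic acid.
2. The vinyl group goes back through a C6 iodide to 7,4'-di-O-benzyl-(2S)-naringenin.
3. Forward: ring C and its stereocentre are bought as (2S)-naringenin. O7/O4' benzylation, C6 iodination and Stille vinylation follow, and the piperidine ring is closed last, on the complete flavanone, by a light-driven radical–polar crossover [4+2] annulation.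
4. Enabling feature: C2'' sits on C6 of ring A, between O5–H and O7 and para to O1. A radical at C2'' is therefore oxidised with loss of the O5 proton to an ortho-quinone methide (C5=O, C6=C2''), and the tethered nitrogen adds to its methide carbon.
5. Stereochemistry: C2 (S) comes from the chiral pool and is kept by base-free steps. C2'' (R) is set by a chiral phosphoric acid in the ring closure (catalyst control, since the two centres are too far apart for substrate control).

Key step: step 5

Assumption: (2S)-naringenin is bought in high enantiomeric purity (to be checked by chiral HPLC before use); which antipode of the phosphoric acid gives the (R) centre must be settled in a trial run.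

**Route**

Step 1
Reactants: 1 (2S)-naringenin
Product: 2 (2S)-7-(benzyloxy)-2-[4-(benzyloxy)phenyl]-5-hydroxychroman-4-one
Conditions: BnOH (2.3 equiv), PPh3, DIAD, THF, 0 °C to rt
Reagents that add atoms: benzyl alcohol, OCc1ccccc1
Why: Mitsunobu etherification should alkylate the two acidic, unchelated phenols (O7 and O4') while the 5-OH, locked in a hydrogen bond to the C4 carbonyl, stays free, and the near-neutral conditions avoid the base-induced ring opening to the chalcone that would racemise C2.

Step 2
Reactants: 2 (2S)-7-(benzyloxy)-2-[4-(benzyloxy)phenyl]-5-hydroxychroman-4-one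
Product: 3 (2S)-7-(benzyloxy)-2-[4-(benzyloxy)phenyl]-5-hydroxy-6-iodochroman-4-one
Conditions: BnMe3N+ ICl2− (1.05 equiv), CaCO3, CH2Cl2/MeOH, rt, dark
Reagents that add atoms: benzyltrimethylammonium dichloroiodate, C[N+](C)(C)Cc1ccccc1.Cl[I-]Cl
Why: Electrophilic aromatic iodination of the phloroglucinol-type ring A should go to C6, the position ortho to the free chelated 5-OH, as this reagent does with 5-hydroxy-7-alkoxyflavonoids; one equivalent of a mild iodonium source leaves the benzyloxyphenyl ring untouched, and CaCO3 takes up the HCl without opening ring C.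

Step 3
Reactants: 3 (2S)-7-(benzyloxy)-2-[4-(benzyloxy)phenyl]-5-hydroxy-6-iodochroman-4-one
Product: 4 (2S)-7-(benzyloxy)-2-[4-(benzyloxy)phenyl]-6-ethenyl-5-hydroxychroman-4-one
Conditions: Bu3SnCH=CH2, Pd(PPh3)4 (5 mol%), toluene, 100 °C, trace BHT
Reagents that add atoms: tributyl(vinyl)stannane, C=C[Sn](CCCC)(CCCC)CCCC
Why: Stille coupling of the aryl iodide tolerates the free phenol and the ketone and needs no base, so the C2 centre should not be touched.

Step 4
Reactants: 5 4-{[(benzyloxy)carbonyl]amino}butanoic acid; 6 N-hydroxyphthalimide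
Product: 7 1,3-dioxoisoindolin-2-yl 4-{[(benzyloxy)carbonyl]amino}butanoate
Conditions: DIC, DMAP (cat.), CH2Cl2, 0 °C to rt
Reagents that add atoms: none
Why: Carbodiimide (Steglich-type) esterification should give the redox-active ester, which carries the radical precursor and the N–H nucleophile three carbons apart.

Step 5
Reactants: 4 (2S)-7-(benzyloxy)-2-[4-(benzyloxy)phenyl]-6-ethenyl-5-hydroxychroman-4-one; 7 1,3-dioxoisoindolin-2-yl 4-{[(benzyloxy)carbonyl]amino}butanoate
Product: 9 benzyl (2R)-2-{(2S)-7-(benzyloxy)-2-[4-(benzyloxy)phenyl]-5-hydroxy-4-oxochroman-6-yl}piperidine-1-carboxylate, via ortho-quinone methide 8 (not isolated)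
Conditions: 7 (1.5 equiv), fac-Ir(ppy)3 (1 mol%), TRIP (10 mol%, enantiomer as required for the (R) centre), CH2Cl2, blue LEDs (450 nm), 0 °C, degassed
Reagents that add atoms: none
Why: Proposed new method: excited tris(2-phenylpyridinato)iridium reduces the N-acyloxyphthalimide 7, which loses phthalimide anion and CO2 to give the primary 3-(Cbz-amino)propyl radical; this adds to the CH2 terminus of the vinyl group of 4 (new C3''–C4'' bond), and the benzylic radical at C2'' is oxidised by the tetravalent iridium and loses the O5 proton to give the neutral ortho-quinone methide 8. The chiral phosphoric acid then binds the quinone methide carbonyl (O5) and the carbamate N–H and delivers nitrogen to one face of the methide carbon in a 6-exo-trig aza-Michael closure (new N1''–C2'' bond), which restores the aromaticity of ring A. The closest known reaction types are the photoredox radical–polar crossover annulation of aryl alkenes with redox-active esters that carry a tethered N–H nucleophile, run with an achiral acid, and the chiral phosphoric acid-catalysed conjugate addition to ortho-quinone methides; their merger in one asymmetric event has not been shown. The C2'' centre should be set by the catalyst alone, because the C2 centre lies on the far side of ring A and cannot bias the closure. The step needs radical attack at the CH2 terminus only (secured by the benzylic stabilisation from O5, O7 and O1), closure through the tethered nitrogen faster than capture by phthalimide or by unreacted 4 (secured by the six-membered tether), and a catalysed closure that outruns the uncatalysed one (secured by the weak nucleophilicity of the carbamate and by the free 5-OH, which turns the cation into a neutral quinone methide that reacts only when acid-bound).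

Step 6
Reactants: 9 benzyl (2R)-2-{(2S)-7-(benzyloxy)-2-[4-(benzyloxy)phenyl]-5-hydroxy-4-oxochroman-6-yl}piperidine-1-carboxylate
Product: 11 (2S)-5,7-dihydroxy-2-(4-hydroxyphenyl)-6-[(2R)-1-methylpiperidin-2-yl]chroman-4-one, via secondary amine 10 (not isolated)
Conditions: H2 (1 atm), Pd/C (10% Pd), aq. HCHO (37%, 1.5 equiv), MeOH/EtOAc, rt
Reagents that add atoms: formaldehyde, C=O
Why: Hydrogenolysis should cleave the two aryl benzyl ethers and the benzyl carbamate (which loses CO2), and the freed secondary amine should then undergo reductive amination with formaldehyde on the same catalyst; the neutral conditions at room temperature should leave both stereocentres, the ketone and the hindered ring C–N and C2–O1 benzylic bonds intact.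

**Compound list**

1 | (2S)-naringenin, (2S)-5,7-dihydroxy-2-(4-hydroxyphenyl)chroman-4-one | O=C1C[C@@H](c2ccc(O)cc2)Oc2cc(O)cc(O)c12 | starting material
2 | (2S)-7-(benzyloxy)-2-[4-(benzyloxy)phenyl]-5-hydroxychroman-4-one | O=C1C[C@@H](c2ccc(OCc3ccccc3)cc2)Oc2cc(OCc3ccccc3)cc(O)c12 | intermediate
3 | (2S)-7-(benzyloxy)-2-[4-(benzyloxy)phenyl]-5-hydroxy-6-iodochroman-4-one | O=C1C[C@@H](c2ccc(OCc3ccccc3)cc2)Oc2cc(OCc3ccccc3)c(I)c(O)c12 | intermediate
4 | (2S)-7-(benzyloxy)-2-[4-(benzyloxy)phenyl]-6-ethenyl-5-hydroxychroman-4-one | O=C1C[C@@H](c2ccc(OCc3ccccc3)cc2)Oc2cc(OCc3ccccc3)c(C=C)c(O)c12 | intermediate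
5 | 4-{[(benzyloxy)carbonyl]amino}butanoic acid | OC(=O)CCCNC(=O)OCc1ccccc1 | starting material
6 | N-hydroxyphthalimide | ON1C(=O)c2ccccc2C1=O | starting material
7 | 1,3-dioxoisoindolin-2-yl 4-{[(benzyloxy)carbonyl]amino}butanoate | O=C(CCCNC(=O)OCc1ccccc1)ON1C(=O)c2ccccc2C1=O | intermediate
8 | ortho-quinone methide, benzyl {5-[(2S)-7-(benzyloxy)-2-[4-(benzyloxy)phenyl]-4,5-dioxo-2,3-dihydrochromen-6-ylidene]pentyl}carbamate (alkene geometry open) | O=C1C[C@@H](c2ccc(OCc3ccccc3)cc2)OC2=C1C(=O)C(=CCCCCNC(=O)OCc1ccccc1)C(OCc1ccccc1)=C2 | intermediate (not isolated)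
9 | benzyl (2R)-2-{(2S)-7-(benzyloxy)-2-[4-(benzyloxy)phenyl]-5-hydroxy-4-oxochroman-6-yl}piperidine-1-carboxylate | O=C(OCc1ccccc1)N1CCCC[C@@H]1c1c(OCc2ccccc2)cc2c(c1O)C(=O)C[C@@H](c1ccc(OCc3ccccc3)cc1)O2 | intermediate
10 | (2S)-5,7-dihydroxy-2-(4-hydroxyphenyl)-6-[(2R)-piperidin-2-yl]chroman-4-one | N1CCCC[C@@H]1c1c(O)cc2c(c1O)C(=O)C[C@@H](c1ccc(O)cc1)O2 | intermediate (not isolated)
11 | (2S)-5,7-dihydroxy-2-(4-hydroxyphenyl)-6-[(2R)-1-methylpiperidin-2-yl]chroman-4-one | CN1CCCC[C@@H]1c1c(O)cc2c(c1O)C(=O)C[C@@H](c1ccc(O)cc1)O2 | target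

**Step count and risks**

Total steps: 6. Longest linear sequence: 5 steps (1, 2, 3, 5, 6); step 4 is a one-step side branch.

Steps most likely to fail:

Step 5 (proposed new method). The ring closure may show poor facial selectivity if the benzylic cation cyclises before it is deprotonated and bound by the chiral acid. The quinone methide may also be captured by unreacted vinylphenol in a hetero-Diels–Alder reaction, and the new centre may erode by acid-promoted reopening of the carbamate to the quinone methide. The fallback uses known chemistry and forms the aryl–piperidine carbon bond instead of the two ring bonds. It sets out from 3: Stille coupling with tributyl(pyridin-2-yl)stannane (Pd(PPh3)4, CuI, toluene, 100 °C) should give (2S)-7-(benzyloxy)-2-[4-(benzyloxy)phenyl]-5-hydroxy-6-(pyridin-2-yl)chroman-4-one F1. Benzyl bromide in acetonitrile at 70 °C should give the 1-benzylpyridinium bromide F2. Asymmetric hydrogenation of the pyridinium salt ([Ir(cod)Cl]2, SynPhos antipode chosen for the (R) centre, H2 40 bar, toluene/CH2Cl2, rt, then NaHCO3 wash) should give (2S)-7-(benzyloxy)-6-[(2R)-1-benzylpiperidin-2-yl]-2-[4-(benzyloxy)phenyl]-5-hydroxychroman-4-one F3. Hydrogenolysis in the presence of formaldehyde (H2, Pd(OH)2/C, aq. HCHO, MeOH, rt) removes the three benzyl groups and methylates nitrogen, and the route is rejoined at 11.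

Step 2. Attack of the iodonium source at C8 (para to the 5-OH) or double iodination would give the wrong or a mixed substitution pattern. The fallback sets out from 2 and uses a reaction that can only go ortho to the free phenol: magnesium-mediated formylation (MgCl2, Et3N, paraformaldehyde, MeCN, reflux), in which formaldehyde is delivered within the O5 magnesium phenoxide, should give (2S)-7-(benzyloxy)-2-[4-(benzyloxy)phenyl]-5-hydroxy-4-oxochroman-6-carbaldehyde F4. Wittig methylenation (Ph3P=CH2 pre-formed from Ph3PCH3Br and KN(SiMe3)2, 2.2 equiv, THF, −78 to 0 °C) then gives 4, where the route is rejoined. The enantiomeric purity at C2 would be checked after both basic operations.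

Step 6. Once ring A is unmasked, formaldehyde may hydroxymethylate or aminomethylate C8, and prolonged hydrogenation may open the benzylic C–N bond of the piperidine or the C2–O1 bond. The fallback sets out from 9 and separates N-methylation from phenol release. Selective cleavage of the carbamate (Pd(OAc)2, Et3SiH, Et3N, CH2Cl2, rt, then MeOH) should give (2S)-7-(benzyloxy)-2-[4-(benzyloxy)phenyl]-5-hydroxy-6-[(2R)-piperidin-2-yl]chroman-4-one F5. Reductive amination (aq. HCHO, NaBH(OAc)3, 1,2-dichloroethane, rt) should give (2S)-7-(benzyloxy)-2-[4-(benzyloxy)phenyl]-5-hydroxy-6-[(2R)-1-methylpiperidin-2-yl]chroman-4-one F6. Hydrogenolysis without formaldehyde (H2, Pd/C, EtOAc/MeOH, rt) then gives 11.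

**Further compounds**

F1 | step 5 | (2S)-7-(benzyloxy)-2-[4-(benzyloxy)phenyl]-5-hydroxy-6-(pyridin-2-yl)chroman-4-one | O=C1C[C@@H](c2ccc(OCc3ccccc3)cc2)Oc2cc(OCc3ccccc3)c(-c3ccccn3)c(O)c12
F2 | step 5 | 1-benzyl-2-{(2S)-7-(benzyloxy)-2-[4-(benzyloxy)phenyl]-5-hydroxy-4-oxochroman-6-yl}pyridinium bromide | O=C1C[C@@H](c2ccc(OCc3ccccc3)cc2)Oc2cc(OCc3ccccc3)c(-c3cccc[n+]3Cc3ccccc3)c(O)c12.[Br-]
F3 | step 5 | (2S)-7-(benzyloxy)-6-[(2R)-1-benzylpiperidin-2-yl]-2-[4-(benzyloxy)phenyl]-5-hydroxychroman-4-one | C(c1ccccc1)N1CCCC[C@@H]1c1c(OCc2ccccc2)cc2c(c1O)C(=O)C[C@@H](c1ccc(OCc3ccccc3)cc1)O2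
F4 | step 2 | (2S)-7-(benzyloxy)-2-[4-(benzyloxy)phenyl]-5-hydroxy-4-oxochroman-6-carbaldehyde | O=Cc1c(OCc2ccccc2)cc2c(c1O)C(=O)C[C@@H](c1ccc(OCc3ccccc3)cc1)O2
F5 | step 6 | (2S)-7-(benzyloxy)-2-[4-(benzyloxy)phenyl]-5-hydroxy-6-[(2R)-piperidin-2-yl]chroman-4-one | N1CCCC[C@@H]1c1c(OCc2ccccc2)cc2c(c1O)C(=O)C[C@@H](c1ccc(OCc3ccccc3)cc1)O2
F6 | step 6 | (2S)-7-(benzyloxy)-2-[4-(benzyloxy)phenyl]-5-hydroxy-6-[(2R)-1-methylpiperidin-2-yl]chroman-4-one | CN1CCCC[C@@H]1c1c(OCc2ccccc2)cc2c(c1O)C(=O)C[C@@H](c1ccc(OCc3ccccc3)cc1)O2
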